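Retrosynthesis: the six phenol benzyl ethers and the amide mask of the carboxyl group come off first. The two bonds at Cα are then cut together, Cα–C(carboxyl) and O(Cα)–C(=O)(naphthoyl), followed by the biaryl bond C4–C1' of the naphthoic acid and then C4–C4a and C1=C2 of its carboxyl-bearing ring.
Enabling feature: the stereocentre Cα carries an acyloxy oxygen (the 2-naphthoate), a carboxyl carbon and the Cβ methylene with its catechol ring. This is exactly the triad that an acid, an isocyanide and an aldehyde deliver in a Passerini reaction.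
Forward: the catechol ring of 3,4-bis(benzyloxy)benzaldehyde becomes ring C4a–C8a of the naphthalene, and ring C1–C4 is annulated onto it by Stobbe condensation and Friedel–Crafts closure. The pendant catechol ring is joined at C4 by Suzuki coupling, the same aldehyde homologated by one carbon supplies the Cβ unit, and acid, aldehyde and a convertible aryl isocyanide are then joined at Cα.
Stereochemistry: the only stereocentre, (R)-Cα, comes from Si-face addition of the isocyanide to the aldehyde inside a chiral phosphoric acid. The later steps are acidic, weakly basic at 0 °C or neutral, so the centre should not be scrambled.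

Key step: step 9

Assumption: the convertible isocyanide and the arylboronic acid are taken as catalogue compounds.
Assumption: the catalyst enantiomer is taken to be whichever one leaves the Si face of the arylacetaldehyde open. Both enantiomers are equally available.

Step 1
Reactants: 1 3,4-bis(benzyloxy)benzaldehyde; 2 diethyl succinate
Product: 3 (E)-4-[3,4-bis(benzyloxy)phenyl]-3-(ethoxycarbonyl)but-3-enoic acid
Conditions: KOtBu, t-BuOH, reflux; then aq. HCl
Reagents that add atoms: none
Why: Stobbe condensation, in which aldol addition of the succinate enolate, lactonisation and base-induced eliminative ring opening deliver the half-ester irreversibly as its carboxylate, with the aryl group trans to CO2Et (E) and therefore cis to the CH2CO2H arm needed for ring closure.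

Step 2
Reactants: 3 (E)-4-[3,4-bis(benzyloxy)phenyl]-3-(ethoxycarbonyl)but-3-enoic acid
Product: 4 ethyl 4-acetoxy-6,7-bis(benzyloxy)-2-naphthoate
Conditions: Ac2O, NaOAc, reflux
Reagents that add atoms: acetic anhydride, CC(=O)OC(C)=O
Why: Classical naphthol annulation of a Stobbe half-ester, in which activation of the acid by Ac2O, intramolecular Friedel–Crafts acylation at the less hindered ring carbon para to the 3-benzyloxy group, enolisation and O-acetylation give the 6,7-dioxygenated 4-acetoxy-2-naphthoate.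

Step 3
Reactants: 4 ethyl 4-acetoxy-6,7-bis(benzyloxy)-2-naphthoate
Product: 5 ethyl 6,7-bis(benzyloxy)-4-hydroxy-2-naphthoate
Conditions: K2CO3, EtOH, rt; then aq. HCl
Reagents that add atoms: none
Why: Base-mediated transesterification, selective because the aryl acetate is far more electrophilic than the conjugated ethyl ester, whose own exchange with ethanol is degenerate.

Step 4
Reactants: 5 ethyl 6,7-bis(benzyloxy)-4-hydroxy-2-naphthoate
Product: 6 ethyl 6,7-bis(benzyloxy)-4-(trifluoromethylsulfonyloxy)-2-naphthoate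
Conditions: Tf2O, pyridine, CH2Cl2, 0 °C
Reagents that add atoms: trifluoromethanesulfonic anhydride, O=S(=O)(OS(=O)(=O)C(F)(F)F)C(F)(F)F
Why: Standard O-sulfonylation of a naphthol, which is the only nucleophilic group in the molecule.

Step 5
Reactants: 6 ethyl 6,7-bis(benzyloxy)-4-(trifluoromethylsulfonyloxy)-2-naphthoate; 7 3,4-bis(benzyloxy)phenylboronic acid
Product: 8 ethyl 6,7-bis(benzyloxy)-4-[3,4-bis(benzyloxy)phenyl]-2-naphthoate
Conditions: Pd(PPh3)4 (5 mol %), K2CO3, toluene/EtOH/H2O, 80 °C
Reagents that add atoms: none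
Why: Suzuki–Miyaura coupling of an aryl triflate on an ester-bearing ring with an electron-rich arylboronic acid forms the C4–C1' bond, while the benzyl ethers are inert and ethanol as co-solvent keeps ester exchange degenerate.

Step 6
Reactants: 8 ethyl 6,7-bis(benzyloxy)-4-[3,4-bis(benzyloxy)phenyl]-2-naphthoate
Product: 9 6,7-bis(benzyloxy)-4-[3,4-bis(benzyloxy)phenyl]-2-naphthoic acid
Conditions: LiOH, THF/EtOH/H2O, 60 °C; then aq. HCl
Reagents that add atoms: lithium hydroxide, [Li+].[OH-]
Why: Plain saponification of the only ester in a molecule whose other groups are base-stable aryl benzyl ethers.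

Step 7
Reactants: 1 3,4-bis(benzyloxy)benzaldehyde
Product: 10 1,2-bis(benzyloxy)-4-(2-methoxyvinyl)benzene (E/Z mixture)
Conditions: Ph3P(CH2OMe)Cl, KOtBu, THF, 0 °C to rt
Reagents that add atoms: (methoxymethyl)triphenylphosphonium chloride, COC[P+](c1ccccc1)(c1ccccc1)c1ccccc1.[Cl-]
Why: Wittig methoxymethylenation is the standard one-carbon homologation of an aromatic aldehyde, and the alkene geometry is of no consequence because both isomers hydrolyse to the same aldehyde.

Step 8
Reactants: 10 1,2-bis(benzyloxy)-4-(2-methoxyvinyl)benzene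
Product: 11 3,4-bis(benzyloxy)phenylacetaldehyde
Conditions: 2 M aq. HCl (cat.), THF, 50 °C; used at once
Reagents that add atoms: water, O
Why: Acid hydrolysis of an enol ether by C-protonation, hydration and loss of methanol leaves the benzyl ethers untouched, and the sensitive aldehyde is carried on without storage.

Step 9
Reactants: 9 6,7-bis(benzyloxy)-4-[3,4-bis(benzyloxy)phenyl]-2-naphthoic acid; 11 3,4-bis(benzyloxy)phenylacetaldehyde; 12 2-(2,2-dimethoxyethyl)phenyl isocyanide
Product: 14 (R)-3-[3,4-bis(benzyloxy)phenyl]-1-{[2-(2,2-dimethoxyethyl)phenyl]amino}-1-oxopropan-2-yl 6,7-bis(benzyloxy)-4-[3,4-bis(benzyloxy)phenyl]-2-naphthoate, via (R)-O-naphthoyl α-hydroxy imidate 13 (not isolated)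
Conditions: TRIP (10 mol %, the enantiomer that furnishes the (R)-anilide), 4 Å MS, CH2Cl2 (0.05 M), −20 °C, 11 added slowly by syringe pump
Reagents that add atoms: none
Why: The chiral phosphoric acid forms a hydrogen-bonded heterodimer with acid 9 and also binds the carbonyl oxygen of 11, so that the isocyanide carbon of 12 adds to the activated aldehyde and makes the Cα–C(carboxyl) bond. The nitrilium carbon is captured by the naphthoate oxygen to give imidate 13, and a Mumm-type O-to-O acyl shift through a five-membered transition state moves the naphthoyl group onto the Cα oxygen to give anilide 14. This is the chiral phosphoric acid catalysed enantioselective Passerini three-component reaction, and no ring is closed. The single new stereocentre is controlled by the 3,3'-aryl pocket of the catalyst, which shields the Re face of the bound aldehyde so that Si-face addition gives (R). The step needs the catalysed path to outrun both the racemic background addition and the self-aldol reaction of the enolisable aldehyde, and the weakly nucleophilic ortho-substituted aryl isocyanide, the high dilution, the low temperature and the low stationary concentration of 11 secure this. The dimethyl acetal and the six benzyl ethers are inert to these weak acids in dry CH2Cl2, and the product cannot epimerise under them.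

Step 10
Reactants: 14 (R)-Passerini anilide
Product: 15 (R)-3-[3,4-bis(benzyloxy)phenyl]-1-(indol-1-yl)-1-oxopropan-2-yl 6,7-bis(benzyloxy)-4-[3,4-bis(benzyloxy)phenyl]-2-naphthoate
Conditions: CSA (10 mol %), 5 Å MS, toluene, 80 °C
Reagents that add atoms: none
Why: Convertible-isocyanide activation, in which acid ionises the acetal, the anilide nitrogen closes on the oxocarbenium carbon and loss of the second methanol aromatises the new ring to an indole, giving an amide without resonance stabilisation while Cα sees no base.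

Step 11
Reactants: 15 (R)-N-acylindole
Product: 17 (R)-3-[3,4-bis(benzyloxy)phenyl]-2-({6,7-bis(benzyloxy)-4-[3,4-bis(benzyloxy)phenyl]-2-naphthoyl}oxy)propanoic acid, via the corresponding (R)-peroxy acid 16 (not isolated)
Conditions: LiOH, H2O2, THF/H2O, 0 °C; then aq. Na2SO3; then aq. HCl to pH 3
Reagents that add atoms: hydrogen peroxide, OO
Why: Perhydrolysis of an activated amide, in which the weakly basic but strongly nucleophilic hydroperoxide anion attacks the N-acylindole carbonyl (further activated by the α-acyloxy group) faster than the conjugated secondary naphthoate and without enolisation at 0 °C, after which sulfite reduces peroxy acid 16 to acid 17.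

Step 12
Reactants: 17 (R)-hexa-O-benzyl acid
Product: 18 eritrichin, (R)-3-(3,4-dihydroxyphenyl)-2-{[4-(3,4-dihydroxyphenyl)-6,7-dihydroxy-2-naphthoyl]oxy}propanoic acid
Conditions: H2 (1 atm), 10 % Pd/C, THF/EtOH, rt; filtration under argon
Reagents that add atoms: none
Why: Catalytic hydrogenolysis cleaves the six aryl benzyl ethers, whereas the O–Cα bond is homobenzylic and not benzylic, so the ester and the stereocentre are retained, and the naphthalene is not reduced at this pressure.

Compound list
1 | 3,4-bis(benzyloxy)benzaldehyde | O=Cc1ccc(OCc2ccccc2)c(OCc2ccccc2)c1 | starting material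
2 | diethyl succinate | CCOC(=O)CCC(=O)OCC | starting material
3 | (E)-4-[3,4-bis(benzyloxy)phenyl]-3-(ethoxycarbonyl)but-3-enoic acid | CCOC(=O)/C(CC(=O)O)=C/c1ccc(OCc2ccccc2)c(OCc2ccccc2)c1 | intermediate
4 | ethyl 4-acetoxy-6,7-bis(benzyloxy)-2-naphthoate | CCOC(=O)c1cc(OC(C)=O)c2cc(OCc3ccccc3)c(OCc3ccccc3)cc2c1 | intermediate
5 | ethyl 6,7-bis(benzyloxy)-4-hydroxy-2-naphthoate | CCOC(=O)c1cc(O)c2cc(OCc3ccccc3)c(OCc3ccccc3)cc2c1 | intermediate
6 | ethyl 6,7-bis(benzyloxy)-4-(trifluoromethylsulfonyloxy)-2-naphthoate | CCOC(=O)c1cc(OS(=O)(=O)C(F)(F)F)c2cc(OCc3ccccc3)c(OCc3ccccc3)cc2c1 | intermediate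
7 | 3,4-bis(benzyloxy)phenylboronic acid | OB(O)c1ccc(OCc2ccccc2)c(OCc2ccccc2)c1 | starting material
8 | ethyl 6,7-bis(benzyloxy)-4-[3,4-bis(benzyloxy)phenyl]-2-naphthoate | CCOC(=O)c1cc(-c2ccc(OCc3ccccc3)c(OCc3ccccc3)c2)c2cc(OCc3ccccc3)c(OCc3ccccc3)cc2c1 | intermediate
9 | 6,7-bis(benzyloxy)-4-[3,4-bis(benzyloxy)phenyl]-2-naphthoic acid | O=C(O)c1cc(-c2ccc(OCc3ccccc3)c(OCc3ccccc3)c2)c2cc(OCc3ccccc3)c(OCc3ccccc3)cc2c1 | intermediate
10 | 1,2-bis(benzyloxy)-4-(2-methoxyvinyl)benzene (E/Z mixture) | COC=Cc1ccc(OCc2ccccc2)c(OCc2ccccc2)c1 | intermediate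
11 | 3,4-bis(benzyloxy)phenylacetaldehyde | O=CCc1ccc(OCc2ccccc2)c(OCc2ccccc2)c1 | intermediate
12 | 2-(2,2-dimethoxyethyl)phenyl isocyanide | [C-]#[N+]c1ccccc1CC(OC)OC | starting material
13 | (R)-O-naphthoyl imidate (α-adduct): mixed anhydride of acid 9 with (R)-3-[3,4-bis(benzyloxy)phenyl]-N-[2-(2,2-dimethoxyethyl)phenyl]-2-hydroxypropanimidic acid | O=C(OC(=Nc1ccccc1CC(OC)OC)[C@H](O)Cc1ccc(OCc2ccccc2)c(OCc2ccccc2)c1)c1cc(-c2ccc(OCc3ccccc3)c(OCc3ccccc3)c2)c2cc(OCc3ccccc3)c(OCc3ccccc3)cc2c1 | intermediate
14 | (R)-3-[3,4-bis(benzyloxy)phenyl]-1-{[2-(2,2-dimethoxyethyl)phenyl]amino}-1-oxopropan-2-yl 6,7-bis(benzyloxy)-4-[3,4-bis(benzyloxy)phenyl]-2-naphthoate | O=C(O[C@H](Cc1ccc(OCc2ccccc2)c(OCc2ccccc2)c1)C(=O)Nc1ccccc1CC(OC)OC)c1cc(-c2ccc(OCc3ccccc3)c(OCc3ccccc3)c2)c2cc(OCc3ccccc3)c(OCc3ccccc3)cc2c1 | intermediate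
15 | (R)-3-[3,4-bis(benzyloxy)phenyl]-1-(indol-1-yl)-1-oxopropan-2-yl 6,7-bis(benzyloxy)-4-[3,4-bis(benzyloxy)phenyl]-2-naphthoate | O=C(O[C@H](Cc1ccc(OCc2ccccc2)c(OCc2ccccc2)c1)C(=O)n1ccc2ccccc21)c1cc(-c2ccc(OCc3ccccc3)c(OCc3ccccc3)c2)c2cc(OCc3ccccc3)c(OCc3ccccc3)cc2c1 | intermediate
16 | (R)-3-[3,4-bis(benzyloxy)phenyl]-2-({6,7-bis(benzyloxy)-4-[3,4-bis(benzyloxy)phenyl]-2-naphthoyl}oxy)propaneperoxoic acid | O=C(O[C@H](Cc1ccc(OCc2ccccc2)c(OCc2ccccc2)c1)C(=O)OO)c1cc(-c2ccc(OCc3ccccc3)c(OCc3ccccc3)c2)c2cc(OCc3ccccc3)c(OCc3ccccc3)cc2c1 | intermediate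
17 | (R)-3-[3,4-bis(benzyloxy)phenyl]-2-({6,7-bis(benzyloxy)-4-[3,4-bis(benzyloxy)phenyl]-2-naphthoyl}oxy)propanoic acid | O=C(O[C@H](Cc1ccc(OCc2ccccc2)c(OCc2ccccc2)c1)C(=O)O)c1cc(-c2ccc(OCc3ccccc3)c(OCc3ccccc3)c2)c2cc(OCc3ccccc3)c(OCc3ccccc3)cc2c1 | intermediate
18 | eritrichin | O=C(O[C@H](Cc1ccc(O)c(O)c1)C(=O)O)c1cc(-c2ccc(O)c(O)c2)c2cc(O)c(O)cc2c1 | target

Total steps: 12. Longest linear sequence: 10 (steps 1–6 and 9–12, from 1).

Steps most likely to fail

Step 9. Enantioface selection may be poor, because an unbranched, enolisable arylacetaldehyde and an aryl isocyanide lie at the edge of what the catalyst pocket differentiates. The racemic background addition or self-condensation of the aldehyde may also compete. The fallback takes the stereocentre from the chiral pool and forms the ester by acylation of a free alcohol. It sets out from acid 9. Commercial sodium (R)-3-(3,4-dihydroxyphenyl)lactate is benzylated at both phenols and at the carboxylate (BnBr, K2CO3, DMF) to give benzyl (R)-3-[3,4-bis(benzyloxy)phenyl]-2-hydroxypropanoate F1. Steglich esterification of this alcohol with 9 (EDC·HCl, DMAP, CH2Cl2, 0 °C) should give benzyl (R)-3-[3,4-bis(benzyloxy)phenyl]-2-({6,7-bis(benzyloxy)-4-[3,4-bis(benzyloxy)phenyl]-2-naphthoyl}oxy)propanoate F2. Hydrogenolysis of all seven benzyl groups (H2, Pd/C, THF/EtOH) comes back to the route at target 18.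

Step 11. The naphthoate may be lost by competing attack of the peroxide anion at the ester carbonyl, or Cα may epimerise by enolisation of the activated amide. The fallback uses a much more reactive acyl azole that is cleaved near neutrality. It sets out from 9 and 11, which are combined under the conditions of step 9 with the convertible reagent 2-nitrophenyl isocyanide in place of 12 to give the (R)-α-naphthoyloxy 2-nitroanilide F3. Zn/NH4Cl (THF/EtOH/H2O, rt) reduces the nitro group without touching the benzyl ethers and gives the (R)-α-naphthoyloxy 2-aminoanilide F4. Diazotisation (t-BuONO, AcOH, CH2Cl2, 0 °C) with closure of the diazonium group onto the amide nitrogen gives the (R)-α-naphthoyloxy N-acylbenzotriazole F5. Water with NaHCO3 in THF at rt hydrolyses this acyl azole and comes back to the route at acid 17.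

Step 8. The arylacetaldehyde may undergo acid-promoted self-condensation and air oxidation while it is being released from the enol ether. The fallback reaches the aldehyde by oxidation under neutral, non-aqueous conditions. It sets out from 1. Wittig methylenation (Ph3PCH3Br, KOtBu, THF) gives 1,2-bis(benzyloxy)-4-vinylbenzene F6. Hydroboration–oxidation (9-BBN, THF; then NaOH, H2O2) gives 2-[3,4-bis(benzyloxy)phenyl]ethanol F7, which can be stored. Dess–Martin oxidation (NaHCO3, CH2Cl2, rt) just before use comes back to the route at aldehyde 11.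

Further compounds
F1 | step 9 | benzyl (R)-3-[3,4-bis(benzyloxy)phenyl]-2-hydroxypropanoate | O[C@H](Cc1ccc(OCc2ccccc2)c(OCc2ccccc2)c1)C(=O)OCc1ccccc1
F2 | step 9 | benzyl (R)-3-[3,4-bis(benzyloxy)phenyl]-2-({6,7-bis(benzyloxy)-4-[3,4-bis(benzyloxy)phenyl]-2-naphthoyl}oxy)propanoate | O=C(O[C@H](Cc1ccc(OCc2ccccc2)c(OCc2ccccc2)c1)C(=O)OCc1ccccc1)c1cc(-c2ccc(OCc3ccccc3)c(OCc3ccccc3)c2)c2cc(OCc3ccccc3)c(OCc3ccccc3)cc2c1
F3 | step 11 | (R)-3-[3,4-bis(benzyloxy)phenyl]-1-[(2-nitrophenyl)amino]-1-oxopropan-2-yl 6,7-bis(benzyloxy)-4-[3,4-bis(benzyloxy)phenyl]-2-naphthoate | O=C(O[C@H](Cc1ccc(OCc2ccccc2)c(OCc2ccccc2)c1)C(=O)Nc1ccccc1[N+](=O)[O-])c1cc(-c2ccc(OCc3ccccc3)c(OCc3ccccc3)c2)c2cc(OCc3ccccc3)c(OCc3ccccc3)cc2c1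
F4 | step 11 | (R)-1-[(2-aminophenyl)amino]-3-[3,4-bis(benzyloxy)phenyl]-1-oxopropan-2-yl 6,7-bis(benzyloxy)-4-[3,4-bis(benzyloxy)phenyl]-2-naphthoate | O=C(O[C@H](Cc1ccc(OCc2ccccc2)c(OCc2ccccc2)c1)C(=O)Nc1ccccc1N)c1cc(-c2ccc(OCc3ccccc3)c(OCc3ccccc3)c2)c2cc(OCc3ccccc3)c(OCc3ccccc3)cc2c1
F5 | step 11 | (R)-1-(benzotriazol-1-yl)-3-[3,4-bis(benzyloxy)phenyl]-1-oxopropan-2-yl 6,7-bis(benzyloxy)-4-[3,4-bis(benzyloxy)phenyl]-2-naphthoate | O=C(O[C@H](Cc1ccc(OCc2ccccc2)c(OCc2ccccc2)c1)C(=O)n1nnc2ccccc21)c1cc(-c2ccc(OCc3ccccc3)c(OCc3ccccc3)c2)c2cc(OCc3ccccc3)c(OCc3ccccc3)cc2c1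
F6 | step 8 | 1,2-bis(benzyloxy)-4-vinylbenzene | C=Cc1ccc(OCc2ccccc2)c(OCc2ccccc2)c1
F7 | step 8 | 2-[3,4-bis(benzyloxy)phenyl]ethanol | OCCc1ccc(OCc2ccccc2)c(OCc2ccccc2)c1
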